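## The problem

Compound 18 is an achiral, fully aromatic 2-arylbenzofuran. Ring A (C3a to C7a) carries a methoxy group at C7 and a 3-hydroxypropyl chain at C5, the furan ring carries a formyl group at C3, and ring B on C2 is a 4-hydroxy-3-methoxyphenyl group. Because the target has no stereocentre, the task is one of regiochemistry: C3a, C5, C7 and C7a of ring A and both furan carbons are substituted, and each substituent must be placed without isomers. Stereocentres that arise on the way are transient; they need no absolute control and direct nothing that survives, so racemic intermediates are acceptable provided the centres are later flattened. The groups that will not survive rough treatment are the aldehyde (conjugated through C2=C3 to an electron-rich aryl group, intolerant of hydride, organometallic and hydrogenation conditions), the oxidisable guaiacyl phenol and the primary alcohol; the electron-rich benzofuran is itself open to electrophiles. The aldehyde must therefore appear late, and any hydrogenolysis must be finished before it exists. The enabling feature is that C2 has only three heavy-atom neighbours (O1, C3 and C1' of ring B), so it can be delivered as one carbon that already carries ring B and acts first as a nucleophile and then as an electrophile, while O1–C7a–C3a–C3 is the four-atom skeleton of an ortho-quinone methide. The pattern of ring A around that unit (methoxy ortho to O1, chain para to O1, one free ortho position at C3a) is that of eugenol, and the formyl carbon sits on the methide carbon C3, where it can travel as a methyl group.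

## Retrosynthesis

**18 ⇒ 17.** The first cut is the O–Si bond of the side chain, which leads from 18 to silyl ether 17. A tert-butyldiphenylsilyl ether is chosen over a smaller silyl group or an ester because it has to pass a sulfinic acid, a Grignard reagent, carbonate, hydrogenation and a quinone oxidant. The forward step only has to spare a phenol and an aryl aldehyde, which buffered fluoride does.

**17 ⇒ 14.** No skeletal bond is cut here. The C3 formyl group is read as a methyl group and the furan as a 2,3-dihydrofuran, which leads to phenol 14 by way of the 3-methylbenzofuran 15 and the hydroxymethyl compound 16. The neighbouring option, cutting C3–CHO and formylating a 3-unsubstituted 2-arylbenzofuran, would add a C–C bond-forming step on a nucleus with competing nucleophilic positions at C4 and C6. Carrying the carbon as a methyl group costs nothing and puts 14 at the oxidation level of the 3-methyl-2-aryl neolignans, whose behaviour towards DDQ is understood. The forward reaction must oxidise C2–H/C3–H and then the C3 methyl group while leaving the benzylic CH2 of the C5 chain alone. The free phenol para to C2 is kept for this purpose, because it channels each oxidation through a quinone-methide-type cation that only the C2/C3/methyl array can form.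

**14 ⇒ 13.** The O–benzyl bond on ring B is cut. The ring B phenol has to be masked while the ylide is made, since a free or silylated para-oxygen would expel the sulfonium group as a para-quinone methide; a benzyl ether is inert to base and to the sulfonium chemistry. It is removed at this point, before any aldehyde or furan double bond exists, so that plain hydrogenolysis suffices. The forward step needs the exocyclic O-benzyl bond to cleave faster than the ring C2–O1 bond.

**13 ⇒ 6 + 9 (key disconnection).** Dihydrobenzofuran 13 is cut at C2–C3 and O1–C2. This removes C2 with ring B as a one-carbon unit and leaves O1, C7a, C3a and C3 as ortho-quinone methide 10. The one-carbon unit must attack C3 as a nucleophile and then accept O1 as an electrophile, which is the profile of a sulfonium ylide: benzylic ylide 11, generated from salt 9. The quinone methide is stored as 2-(1-sulfonylethyl)phenol 6, from which base releases it, and the two partners join through betaine 12. Two neighbouring cuts were weighed: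
- O1–C2 together with C3–C3a (aryl ether formation, then Friedel–Crafts closure) tends to place the aryl group at C3 rather than C2.
- C2–aryl together with O1–C7a calls for transition-metal couplings on halogenated intermediates.

The chosen cut divides the molecule into two phenylpropanoid-sized halves, neither containing a ring still to be formed. The forward reaction needs C-attack of the ylide on the methide carbon, addition faster than proton loss from the methide methyl group, and ring closure faster than elimination. The relative configuration at C2/C3 is immaterial because both centres are removed later.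

**6 ⇒ 5 ⇒ 4.** Sulfone 6 is cut at the benzylic C–S bond to alcohol 5 and a sulfinic acid. This is the standard way to make a shelf-stable quinone methide precursor, and it only asks the benzylic alcohol to ionise ortho to the phenol. Alcohol 5 is cut at C3–CH3 to salicylaldehyde 4 and a methyl Grignard reagent. This bond brings in the carbon that ends as the formyl group.

**4 ⇒ 3 ⇒ 2 ⇒ 1.** The C3a–C3 bond of 4 is cut by an ortho-formylation transform to phenol 3. The reaction has only one site available, since the para position carries the chain and the other ortho position the methoxy group. Phenol 3 is traced to diol 2 (O–Si) and 2 to eugenol (1) by an anti-Markovnikov hydration transform. Eugenol already holds the whole of ring A with its oxygen pattern and the three chain carbons.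

**9 ⇒ 8 ⇒ 7.** Salt 9 is cut at the benzylic C–S bond to alcohol 8 and a dialkyl sulfide, and 8 is the reduction product of aldehyde 7, the commercial benzyl ether of vanillin. Making the salt directly from the alcohol avoids an unstable electron-rich benzylic halide and gives a non-nucleophilic counter-ion.

## Roads not taken

**Alternative 1:** Ring A is cut at C7–C7a and at C4=C5, so it is built onto a preformed 2-arylfuran.
- Forward key step: furan aldehyde A1 would undergo Stobbe condensation with a succinate diester to half-ester A2. Heating A2 with acetic anhydride and NaOAc would acylate the free furan alpha-carbon and close ring A as the 7-acetoxy-5-ester A3.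
- Merits: classical, metal-free, regiochemically unambiguous, and better precedented as a ring closure than a benzylic ylide annulation.
- Weak points: A3 has the right atoms in the wrong state at three places. The C7 acetate must become a methyl ether, the C5 ester must be extended by two carbons and reduced, and C3 has no carbon yet and would need formylation. A1 is itself a coupling product.
- Comparison: this road builds by annulation a substitution pattern that eugenol supplies ready-made. Its ring-forming step is the safer one. Against that the chosen plan sets a sequence about half as long, in which every carbon of 18 is in place after step 8.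

**Alternative 2:** Ring A is cut at C7–C6, C5–C4 and C4–C3a.
- Forward key step: Fischer carbene complex A4, (CO)5Cr=C(OMe)(furyl) with zerovalent chromium, would be heated with terminal alkyne A5 to give 4-hydroxybenzofuran A6 in a Dötz benzannulation.
- Merits: highly convergent; the chain and the methoxy group are placed by the inherent regiochemistry of the annulation; C3 is already at the aldehyde oxidation level as an acetal. In that last respect this road is better than the chosen plan, which needs a late oxidation.
- Weak points: the annulation leaves a hydroxyl group at C4 that the target lacks, so triflation and reductive removal must follow. A6 is an air-sensitive hydroquinone monoether. Chromium is used stoichiometrically. A4 requires a trisubstituted furan made over several steps and a lithiation.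
- Comparison: the chosen plan sets its one-operation DDQ oxidation against the acetal advantage. It is shorter and needs neither stoichiometric metal nor a deoxygenation.

**Alternative 3:** The furan ring is cut at O1–C2 and at the bond from C3 to the carbonyl carbon.
- Forward key step: alkynylphenol A7 (Sonogashira coupling of an ortho-iodinated eugenol-derived phenol with an arylacetylene made from 7) would be treated with PdCl2 and CuCl2 under CO in methanol. Oxypalladation by divalent palladium, CO insertion and methanolysis would give ester A8.
- Merits: this is the most direct and best documented entry to 2-aryl-3-carbonylbenzofurans. It forms the aromatic furan at once, creates no stereocentres to discard, needs no dehydrogenation, and brings in the C3 carbon in the ring-forming step. In precedent for the ring closure it is stronger than the chosen plan, and in length about equal.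
- Weak points: protodepalladation can compete and give the 3-unsubstituted benzofuran. The ester must be reduced and the resulting benzylic alcohol reoxidised selectively beside the primary alcohol. The benzyl group then has to come off in the presence of the aldehyde. Iodination and alkyne synthesis are needed, and CO must be handled.
- Comparison: the chosen plan sets against this that it uses no noble metal, no CO and no halogenated intermediate, that both fragments come from 1 and 7 by simple functional-group operations, and that C3 reaches the aldehyde level in one oxidative operation instead of a reduction–oxidation pair. If the ylide annulation failed beyond repair, this alternative would be the replacement.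

Key step: step 8

Remarks on the chemistry:
- 18 is achiral. Compounds 5, 6, 12, 13 and 14 are racemates; where two stereocentres are present, one enantiomer of the racemate is drawn.
- p-Toluenesulfinic acid is taken as freshly liberated from its commercial sodium salt.

## Route

Step 1
Reactants: 1 eugenol (4-allyl-2-methoxyphenol)
Product: 2 4-(3-hydroxypropyl)-2-methoxyphenol
Conditions: 9-BBN (2.5 equiv), THF, 0 °C to rt; then NaOH, H2O2, 0 °C to rt
Reagents that add atoms: hydrogen peroxide, OO
Why: Anti-Markovnikov hydroboration–oxidation of the terminal allyl group; the bulky borane puts boron on the terminal carbon, and the phenol only consumes one equivalent of borane as an aryloxyborane that is hydrolysed on work-up.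

Step 2
Reactants: 2 4-(3-hydroxypropyl)-2-methoxyphenol
Product: 3 4-[3-(tert-butyldiphenylsilyloxy)propyl]-2-methoxyphenol
Conditions: TBDPSCl (1.05 equiv), imidazole, CH2Cl2, 0 °C
Reagents that add atoms: tert-butyl(chloro)diphenylsilane, CC(C)(C)[Si](Cl)(c1ccccc1)c1ccccc1
Why: Chemoselective silylation; with a bulky chlorosilane and imidazole the unhindered primary alcohol should react faster than the less nucleophilic, hydrogen-bonded guaiacol hydroxyl.

Step 3
Reactants: 3 4-[3-(tert-butyldiphenylsilyloxy)propyl]-2-methoxyphenol
Product: 4 2-hydroxy-3-methoxy-5-[3-(tert-butyldiphenylsilyloxy)propyl]benzaldehyde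
Conditions: MgCl2, Et3N, (CH2O)n, MeCN, reflux
Reagents that add atoms: paraformaldehyde (formaldehyde), C=O
Why: Magnesium-mediated ortho-formylation of a phenol (Casnati–Skattebøl); the magnesium phenoxide delivers formaldehyde to the only free ortho position, and a second formaldehyde oxidises the benzylic alkoxide by hydride transfer.

Step 4
Reactants: 4 2-hydroxy-3-methoxy-5-[3-(tert-butyldiphenylsilyloxy)propyl]benzaldehyde
Product: 5 racemic 2-(1-hydroxyethyl)-6-methoxy-4-[3-(tert-butyldiphenylsilyloxy)propyl]phenol
Conditions: MeMgBr (3 equiv), THF, 0 °C; then aq NH4Cl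
Reagents that add atoms: methylmagnesium bromide, C[Mg]Br
Why: Grignard addition to the aldehyde after the first equivalent has formed the magnesium phenoxide; the new stereocentre is racemic and is destroyed in step 8.

Step 5
Reactants: 5 racemic 2-(1-hydroxyethyl)-6-methoxy-4-[3-(tert-butyldiphenylsilyloxy)propyl]phenol
Product: 6 racemic 2-methoxy-6-[1-(p-tolylsulfonyl)ethyl]-4-[3-(tert-butyldiphenylsilyloxy)propyl]phenol
Conditions: p-TolSO2H (1.5 equiv), CH2Cl2, rt
Reagents that add atoms: p-toluenesulfinic acid, Cc1ccc(cc1)S(=O)O
Why: Acid-promoted substitution of an ortho-hydroxybenzylic alcohol; the sulfinic acid ionises the alcohol and sulfinate captures the cation at sulfur, giving the sulfone as the thermodynamic product, which is the standard preparation of 2-(1-sulfonylalkyl)phenols.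

Step 6
Reactants: 7 4-benzyloxy-3-methoxybenzaldehyde
Product: 8 (4-benzyloxy-3-methoxyphenyl)methanol
Conditions: NaBH4, MeOH, 0 °C
Reagents that add atoms: none
Why: Borohydride reduction of an aromatic aldehyde; the benzyl ether is inert.

Step 7
Reactants: 8 (4-benzyloxy-3-methoxyphenyl)methanol
Product: 9 (4-benzyloxy-3-methoxybenzyl)dimethylsulfonium tetrafluoroborate
Conditions: Me2S (5 equiv), HBF4·OEt2 (1.0 equiv), CH2Cl2, 0 °C; Et2O (precipitation)
Reagents that add atoms: dimethyl sulfide, CSC; tetrafluoroboric acid (diethyl ether complex), [H+].F[B-](F)(F)F
Why: Sulfonium salt formation from a benzylic alcohol, a sulfide and a strong acid; the para-alkoxy group makes ionisation easy at 0 °C, the single equivalent of acid is consumed as water so the aryl benzyl ether is not left in acid, and tetrafluoroborate cannot dealkylate the salt.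

Step 8
Reactants: 6 racemic 2-methoxy-6-[1-(p-tolylsulfonyl)ethyl]-4-[3-(tert-butyldiphenylsilyloxy)propyl]phenol; 9 (4-benzyloxy-3-methoxybenzyl)dimethylsulfonium tetrafluoroborate
Product: 13 racemic trans-(2R,3R)-2-(4-benzyloxy-3-methoxyphenyl)-7-methoxy-3-methyl-5-[3-(tert-butyldiphenylsilyloxy)propyl]-2,3-dihydrobenzofuran, via ortho-quinone methide 10 (not isolated), via benzylic sulfonium ylide 11 (not isolated), via phenoxide sulfonium betaine 12 (not isolated)
Conditions: 9 (1.5 equiv), Cs2CO3 (3 equiv), MeCN/CH2Cl2, 0 °C; 6 added slowly; then rt
Reagents that add atoms: none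
Why: Cs2CO3 deprotonates the phenol of 6, and E1cB loss of p-toluenesulfinate gives quinone methide 10, while the same base deprotonates 9 at its benzylic carbon to give ylide 11. The ylide carbon adds to the exocyclic methide carbon of 10, forming C2–C3 and restoring the aromaticity of ring A in betaine 12. The phenoxide of 12 then displaces dimethyl sulfide from C2 in an intramolecular SN2 reaction, forming O1–C2 and closing the dihydrofuran in the 5-exo-tet mode. The closest known reaction type is the [4+1] annulation of quinone methides released by carbonate from 2-(1-sulfonylalkyl)phenols with sulfonium ylides to give trans-2,3-dihydrobenzofurans; it is best documented for carbonyl-stabilised ylides, and the semi-stabilised benzylic ylide used here is more nucleophilic but less persistent. C2 and C3 are set under substrate control: the betaine rotamer that closes holds the C2 aryl and C3 methyl groups on opposite sides of the forming ring, so the trans racemate is expected, and because step 10 flattens both centres any cis component can be carried forward. The step needs conjugate addition to outrun proton loss from the methide methyl group and benzyl transfer from 9 to the phenoxide; slow addition of 6 to excess salt and base at 0 °C keeps each quinone methide molecule in the presence of ylide, and rearomatisation of ring A makes the C-addition fast and irreversible. The tetrafluoroborate counter-ion and the benzyl ether on ring B keep 9 from dealkylation and from collapse to a para-quinone methide.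

Step 9
Reactants: 13 racemic trans-(2R,3R)-2-(4-benzyloxy-3-methoxyphenyl)-7-methoxy-3-methyl-5-[3-(tert-butyldiphenylsilyloxy)propyl]-2,3-dihydrobenzofuran
Product: 14 racemic trans-4-[(2R,3R)-7-methoxy-3-methyl-5-[3-(tert-butyldiphenylsilyloxy)propyl]-2,3-dihydrobenzofuran-2-yl]-2-methoxyphenol
Conditions: H2 (1 atm), Pd/C (10%), EtOAc, rt
Reagents that add atoms: none
Why: Hydrogenolysis of an aryl benzyl ether; the unhindered exocyclic O–CH2Ph bond should cleave well before the cyclic C2–O1 bond if the reaction is stopped after one equivalent of hydrogen, and no aldehyde or reducible alkene is present yet.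

Step 10
Reactants: 14 racemic trans-4-[(2R,3R)-7-methoxy-3-methyl-5-[3-(tert-butyldiphenylsilyloxy)propyl]-2,3-dihydrobenzofuran-2-yl]-2-methoxyphenol
Product: 17 2-(4-hydroxy-3-methoxyphenyl)-7-methoxy-5-[3-(tert-butyldiphenylsilyloxy)propyl]benzofuran-3-carbaldehyde, via 3-methylbenzofuran phenol 15 (not isolated), via 3-hydroxymethylbenzofuran phenol 16 (not isolated)
Conditions: DDQ (1.1 equiv), 1,4-dioxane, rt; then H2O, DDQ (2.2 equiv), rt
Reagents that add atoms: water, O
Why: DDQ dehydrogenation of a 2-aryl-2,3-dihydrobenzofuran to 15, then DDQ/water oxidation of a methyl group that is vinylogously para to a phenol, through alcohol 16 to the aldehyde; this is the reaction type known for phenolic 3-methyl-2-aryl neolignans of the isoeugenol-dimer family, for 4-propenylphenols (to cinnamaldehydes) and for 3-alkylindoles (to 3-acylindoles). The free phenol lets every hydride abstraction pass through a quinone-methide-type cation confined to C2, C3 and the methyl carbon, and the aldehyde formed deactivates the system towards further oxidation. Both stereocentres disappear here.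

Step 11
Reactants: 17 2-(4-hydroxy-3-methoxyphenyl)-7-methoxy-5-[3-(tert-butyldiphenylsilyloxy)propyl]benzofuran-3-carbaldehyde
Product: 18 2-(4-hydroxy-3-methoxyphenyl)-5-(3-hydroxypropyl)-7-methoxybenzofuran-3-carbaldehyde (target)
Conditions: Bu4NF, AcOH, THF, rt
Reagents that add atoms: none
Why: Fluoride cleavage of a primary silyl ether; the acetic acid buffer keeps the phenol and the aldehyde away from strongly basic fluoride.

## Compound list

1 | eugenol (4-allyl-2-methoxyphenol) | C=CCc1ccc(O)c(OC)c1 | starting material
2 | 4-(3-hydroxypropyl)-2-methoxyphenol | COc1cc(CCCO)ccc1O | intermediate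
3 | 4-[3-(tert-butyldiphenylsilyloxy)propyl]-2-methoxyphenol | COc1cc(CCCO[Si](c2ccccc2)(c2ccccc2)C(C)(C)C)ccc1O | intermediate
4 | 2-hydroxy-3-methoxy-5-[3-(tert-butyldiphenylsilyloxy)propyl]benzaldehyde | COc1cc(CCCO[Si](c2ccccc2)(c2ccccc2)C(C)(C)C)cc(C=O)c1O | intermediate
5 | racemic 2-(1-hydroxyethyl)-6-methoxy-4-[3-(tert-butyldiphenylsilyloxy)propyl]phenol | COc1cc(CCCO[Si](c2ccccc2)(c2ccccc2)C(C)(C)C)cc(C(C)O)c1O | intermediate
6 | racemic 2-methoxy-6-[1-(p-tolylsulfonyl)ethyl]-4-[3-(tert-butyldiphenylsilyloxy)propyl]phenol | COc1cc(CCCO[Si](c2ccccc2)(c2ccccc2)C(C)(C)C)cc(C(C)S(=O)(=O)c2ccc(C)cc2)c1O | intermediate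
7 | 4-benzyloxy-3-methoxybenzaldehyde | COc1cc(C=O)ccc1OCc1ccccc1 | starting material
8 | (4-benzyloxy-3-methoxyphenyl)methanol | COc1cc(CO)ccc1OCc1ccccc1 | intermediate
9 | (4-benzyloxy-3-methoxybenzyl)dimethylsulfonium tetrafluoroborate | C[S+](C)Cc1ccc(OCc2ccccc2)c(OC)c1.F[B-](F)(F)F | intermediate
10 | (6E)-6-ethylidene-2-methoxy-4-[3-(tert-butyldiphenylsilyloxy)propyl]cyclohexa-2,4-dien-1-one | C/C=C1\C=C(CCCO[Si](c2ccccc2)(c2ccccc2)C(C)(C)C)C=C(OC)C1=O | intermediate
11 | (4-benzyloxy-3-methoxyphenyl)(dimethylsulfonio)methanide | C[S+](C)[CH-]c1ccc(OCc2ccccc2)c(OC)c1 | intermediate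
12 | racemic [(1S,2R)-1-(4-benzyloxy-3-methoxyphenyl)-2-[3-methoxy-2-oxido-5-[3-(tert-butyldiphenylsilyloxy)propyl]phenyl]propyl]dimethylsulfonium (betaine) | COc1cc(CCCO[Si](c2ccccc2)(c2ccccc2)C(C)(C)C)cc([C@@H](C)[C@@H](c2ccc(OCc3ccccc3)c(OC)c2)[S+](C)C)c1[O-] | intermediate
13 | racemic trans-(2R,3R)-2-(4-benzyloxy-3-methoxyphenyl)-7-methoxy-3-methyl-5-[3-(tert-butyldiphenylsilyloxy)propyl]-2,3-dihydrobenzofuran | COc1cc(CCCO[Si](c2ccccc2)(c2ccccc2)C(C)(C)C)cc2c1O[C@@H](c1ccc(OCc3ccccc3)c(OC)c1)[C@@H]2C | intermediate
14 | racemic trans-4-[(2R,3R)-7-methoxy-3-methyl-5-[3-(tert-butyldiphenylsilyloxy)propyl]-2,3-dihydrobenzofuran-2-yl]-2-methoxyphenol | COc1cc(CCCO[Si](c2ccccc2)(c2ccccc2)C(C)(C)C)cc2c1O[C@@H](c1ccc(O)c(OC)c1)[C@@H]2C | intermediate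
15 | 4-[7-methoxy-3-methyl-5-[3-(tert-butyldiphenylsilyloxy)propyl]benzofuran-2-yl]-2-methoxyphenol | COc1cc(-c2oc3c(OC)cc(CCCO[Si](c4ccccc4)(c4ccccc4)C(C)(C)C)cc3c2C)ccc1O | intermediate
16 | 4-[3-(hydroxymethyl)-7-methoxy-5-[3-(tert-butyldiphenylsilyloxy)propyl]benzofuran-2-yl]-2-methoxyphenol | COc1cc(-c2oc3c(OC)cc(CCCO[Si](c4ccccc4)(c4ccccc4)C(C)(C)C)cc3c2CO)ccc1O | intermediate
17 | 2-(4-hydroxy-3-methoxyphenyl)-7-methoxy-5-[3-(tert-butyldiphenylsilyloxy)propyl]benzofuran-3-carbaldehyde | COc1cc(-c2oc3c(OC)cc(CCCO[Si](c4ccccc4)(c4ccccc4)C(C)(C)C)cc3c2C=O)ccc1O | intermediate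
18 | 2-(4-hydroxy-3-methoxyphenyl)-5-(3-hydroxypropyl)-7-methoxybenzofuran-3-carbaldehyde | COc1cc(-c2oc3c(OC)cc(CCCO)cc3c2C=O)ccc1O | target

## Step count and risk

Total step count: 11. Longest linear sequence: 9 steps (steps 1–5 and 8–11, from eugenol); the ring B branch contributes steps 6 and 7.

**Step 8 (key step).**
- What may go wrong: proton loss from the methide methyl group of the quinone methide (tautomerisation to a vinylphenol) before the ylide arrives; benzyl transfer from the electron-rich sulfonium salt to the phenoxide; decay of the semi-stabilised ylide by Sommelet–Hauser rearrangement or methylide transfer; elimination of dimethyl sulfide from the betaine instead of ring closure. All stem from the ylide being more basic and shorter-lived than the carbonyl-stabilised ylides for which this annulation is best established.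
- Fallback: sets out from 5 and returns at 15; it builds the furan by a different, known ring construction. Oxidation of the benzylic alcohol of 5 with MnO2 gives 1-[2-hydroxy-3-methoxy-5-[3-(tert-butyldiphenylsilyloxy)propyl]phenyl]ethanone F1. Acylation of its phenol with 4-benzyloxy-3-methoxybenzoyl chloride (Et3N, DMAP) gives 2-acetyl-6-methoxy-4-[3-(tert-butyldiphenylsilyloxy)propyl]phenyl 4-benzyloxy-3-methoxybenzoate F2. McMurry-type reductive keto-ester coupling (TiCl3, Zn, THF, reflux) forms C2=C3 and gives 2-(4-benzyloxy-3-methoxyphenyl)-7-methoxy-3-methyl-5-[3-(tert-butyldiphenylsilyloxy)propyl]benzofuran F3. Hydrogenolysis (H2, Pd/C) then gives 15, which enters step 10 at its second stage (DDQ 2.2 equiv, wet dioxane).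

**Step 10.**
- What may go wrong: over-oxidation of the guaiacyl phenol to quinonoid material; hydride abstraction at the benzylic CH2 of the C5 chain; stalling at the alcohol stage; intermolecular capture of the cation by a phenol instead of water.
- Fallback: sets out from 14 and returns at 17; the phenol is masked and the oxygen is delivered by a selenium ene/sigmatropic sequence instead of phenol-driven hydride abstraction. DDQ is limited to 1.1 equiv in dry dioxane and 15 is isolated. Acetylation (Ac2O, pyridine) gives 4-[7-methoxy-3-methyl-5-[3-(tert-butyldiphenylsilyloxy)propyl]benzofuran-2-yl]-2-methoxyphenyl acetate F4. Riley oxidation (SeO2, 1,4-dioxane, reflux) gives 4-[3-formyl-7-methoxy-5-[3-(tert-butyldiphenylsilyloxy)propyl]benzofuran-2-yl]-2-methoxyphenyl acetate F5. Mild methanolysis (K2CO3, MeOH) then gives 17.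

**Step 7.**
- What may go wrong: cleavage of the aryl benzyl ether by the acid–sulfide pair, or Friedel–Crafts self-alkylation by the benzylic cation before the sulfide traps it.
- Fallback: sets out from 8 and returns at 9; acid-mediated ionisation is replaced by SN2 alkylation of the sulfide. PBr3 (Et2O, 0 °C) converts 8 into 4-benzyloxy-3-methoxybenzyl bromide F6, which alkylates Me2S in CH2Cl2/water in the presence of NaBF4 to give 9.

**Step 2.**
- What may go wrong: silylation at the phenol competing with silylation at the primary alcohol, giving mixtures.
- Fallback: sets out from 2 and returns at 3; over-protection followed by selective release. Excess TBDPSCl and imidazole in DMF give tert-butyl[2-methoxy-4-[3-(tert-butyldiphenylsilyloxy)propyl]phenoxy]diphenylsilane F7. K2CO3 in MeOH then cleaves only the aryl silyl ether to give 3.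

**Step 3.**
- What may go wrong: slow or incomplete formylation because the ortho-methoxy group chelates magnesium and crowds the reacting position, and condensation of the intermediate salicyl alkoxide with unreacted phenol to diarylmethanes.
- Fallback: sets out from 3 and returns at 4; the carbon is introduced at the alcohol level and oxidised separately. Lederer–Manasse hydroxymethylation (aqueous CH2O, NaOH, THF, rt) gives 2-(hydroxymethyl)-6-methoxy-4-[3-(tert-butyldiphenylsilyloxy)propyl]phenol F8, and MnO2 in CH2Cl2 oxidises the benzylic alcohol to 4.

## Further compounds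

F1 | step 8 | 1-[2-hydroxy-3-methoxy-5-[3-(tert-butyldiphenylsilyloxy)propyl]phenyl]ethanone | COc1cc(CCCO[Si](c2ccccc2)(c2ccccc2)C(C)(C)C)cc(C(C)=O)c1O
F2 | step 8 | 2-acetyl-6-methoxy-4-[3-(tert-butyldiphenylsilyloxy)propyl]phenyl 4-benzyloxy-3-methoxybenzoate | COc1cc(CCCO[Si](c2ccccc2)(c2ccccc2)C(C)(C)C)cc(C(C)=O)c1OC(=O)c1ccc(OCc2ccccc2)c(OC)c1
F3 | step 8 | 2-(4-benzyloxy-3-methoxyphenyl)-7-methoxy-3-methyl-5-[3-(tert-butyldiphenylsilyloxy)propyl]benzofuran | COc1cc(-c2oc3c(OC)cc(CCCO[Si](c4ccccc4)(c4ccccc4)C(C)(C)C)cc3c2C)ccc1OCc1ccccc1
F4 | step 10 | 4-[7-methoxy-3-methyl-5-[3-(tert-butyldiphenylsilyloxy)propyl]benzofuran-2-yl]-2-methoxyphenyl acetate | CC(=O)Oc1ccc(-c2oc3c(OC)cc(CCCO[Si](c4ccccc4)(c4ccccc4)C(C)(C)C)cc3c2C)cc1OC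
F5 | step 10 | 4-[3-formyl-7-methoxy-5-[3-(tert-butyldiphenylsilyloxy)propyl]benzofuran-2-yl]-2-methoxyphenyl acetate | CC(=O)Oc1ccc(-c2oc3c(OC)cc(CCCO[Si](c4ccccc4)(c4ccccc4)C(C)(C)C)cc3c2C=O)cc1OC
F6 | step 7 | 4-benzyloxy-3-methoxybenzyl bromide | COc1cc(CBr)ccc1OCc1ccccc1
F7 | step 2 | tert-butyl[2-methoxy-4-[3-(tert-butyldiphenylsilyloxy)propyl]phenoxy]diphenylsilane | COc1cc(CCCO[Si](c2ccccc2)(c2ccccc2)C(C)(C)C)ccc1O[Si](c1ccccc1)(c1ccccc1)C(C)(C)C
F8 | step 3 | 2-(hydroxymethyl)-6-methoxy-4-[3-(tert-butyldiphenylsilyloxy)propyl]phenol | COc1cc(CCCO[Si](c2ccccc2)(c2ccccc2)C(C)(C)C)cc(CO)c1O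
A1 | alternative 1 | 5-(4-benzyloxy-3-methoxyphenyl)furan-3-carbaldehyde | O=Cc1coc(-c2ccc(OCc3ccccc3)c(OC)c2)c1
A2 | alternative 1 | (E)-4-[5-(4-benzyloxy-3-methoxyphenyl)furan-3-yl]-3-(ethoxycarbonyl)but-3-enoic acid | CCOC(=O)/C(CC(=O)O)=C/c1coc(-c2ccc(OCc3ccccc3)c(OC)c2)c1
A3 | alternative 1 | ethyl 7-acetoxy-2-(4-benzyloxy-3-methoxyphenyl)benzofuran-5-carboxylate | CCOC(=O)c1cc(OC(C)=O)c2oc(-c3ccc(OCc4ccccc4)c(OC)c3)cc2c1
A4 | alternative 2 | pentacarbonyl{[4-(1,3-dioxolan-2-yl)-5-(3-methoxy-4-triisopropylsilyloxyphenyl)furan-2-yl](methoxy)methylidene}chromium | COC(=[Cr])c1cc(C2OCCO2)c(-c2ccc(O[Si](C(C)C)(C(C)C)C(C)C)c(OC)c2)o1.[C-]#[O+].[C-]#[O+].[C-]#[O+].[C-]#[O+].[C-]#[O+]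
A5 | alternative 2 | tert-butyl(dimethyl)(pent-4-yn-1-yloxy)silane | C#CCCCO[Si](C)(C)C(C)(C)C
A6 | alternative 2 | 3-(1,3-dioxolan-2-yl)-7-methoxy-2-(3-methoxy-4-triisopropylsilyloxyphenyl)-5-[3-(tert-butyldimethylsilyloxy)propyl]benzofuran-4-ol | COc1cc(CCCO[Si](C)(C)C(C)(C)C)c(O)c2c(C3OCCO3)c(-c3ccc(O[Si](C(C)C)(C(C)C)C(C)C)c(OC)c3)oc12
A7 | alternative 3 | 4-(3-acetoxypropyl)-2-[(4-benzyloxy-3-methoxyphenyl)ethynyl]-6-methoxyphenol | COc1cc(CCCOC(C)=O)cc(C#Cc2ccc(OCc3ccccc3)c(OC)c2)c1O
A8 | alternative 3 | methyl 5-(3-acetoxypropyl)-2-(4-benzyloxy-3-methoxyphenyl)-7-methoxybenzofuran-3-carboxylate | COC(=O)c1c(-c2ccc(OCc3ccccc3)c(OC)c2)oc2c(OC)cc(CCCOC(C)=O)cc12
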